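## Structural features

The target is a biflavone ether: two 2-aryl-4H-chromen-4-one units held together by a single diaryl ether oxygen that joins C4' of ring B of flavone 1 to C8 of ring A of flavone 2. Flavone 1 carries 5-OH and 7-OMe. Flavone 2 carries 5-OH, 7-OMe, the 8-aryloxy group and a free 4'-OH. There is no stereocenter, so every problem is one of regiochemistry and of telling five phenolic oxygens apart (two methylated, three free). The fragile elements are the pyranone rings, which are vinylogous esters that hard nucleophiles can open, and the 5-hydroxy-8-oxygenated ring A of flavone 2. That ring is a latent para-hydroquinone, and once its 5-OH is free a base-opened pyranone can reclose on the other oxygen and move the 8-substituent to C6. The real difficulty is the ether at C8 of flavone 2, which lies between the 7-methoxy group and the ring oxygen on a 1,2,3,5-tetraoxygenated benzene. Ring A of flavone 1 is a phloroglucinol monomethyl ether acylated at C4a between two oxygens (on C5 and C8a) that are equivalent until the pyranone closes, with the methoxy group para to the acyl carbon. The key step exploits this: a 4-methoxy-2-pyrone with a 2-oxoalkyl chain on C6 delivers exactly this pattern, the side-chain methylene becoming C4a and the lactone carbonyl carbon and pyrone C6 becoming the two oxygen-bearing carbons.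

## Logic of the disconnections

19 from 18. The O–CH2Ph bond at the 4'-oxygen of flavone 2 and the O–CH3 bond at its 5-oxygen are added in the retro sense. The para phenol and the peri phenol of flavone 2 must stay masked through all base and organolithium chemistry, and both ethers fall to one Lewis acid. The gain is a substrate with a single free phenol and no route for 8-to-6 isomerization. The demand is that the forward cleavage spare two 7-methyl ethers and the diaryl ether.

18 from 16. The O1–C2 bond of the pyranone of flavone 1 is cut and two hydrogens are returned to C2/C3. Oxidative cyclization of a 2'-hydroxychalcone is dependable, and the two phenols of 16 are equivalent, so only one flavone can form. The gain is the removal of one heterocycle. The demand is an oxidant that leaves the electron-rich rings and the benzyl ether alone.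

16 from 14. The C4a–C5 bond of ring A of flavone 1 is cut, which converts the benzene ring into a 2-pyrone carrying the cinnamoylmethyl chain on C6. The methylation pattern (7-OMe against two free phenols) is then inherited from the pyrone and needs no selective alkylation of a phloroglucinol. The gain is the exchange of an aromatic ring for a purchased heterocycle. The demand is Claisen-type closure rather than aldol closure, in the presence of an enone.

14 from 10 and 11. The bond between the side-chain methylene and the ketone carbon is cut. The methylene is the 6-methyl group of 11 and the ketone carbon is the carboxyl carbon of 10. The gain is a convergent union of the whole flavone 2 half with a commercial pyrone. The demand is C-acylation at the carbonyl rather than conjugate addition, with enough base equivalents for the acidic product.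

10 from 8 and 9. The Cα=Cβ double bond of the cinnamic acid is cut, giving an aryl aldehyde and a two-carbon acid donor. The gain is that the aldehyde also serves as the activating group for the ether synthesis one step earlier. The demand is E-selective condensation under conditions that leave the flavone untouched.

8 from 5 and 6. The diaryl ether is cut on the benzaldehyde side (aryl C4–O), and the 5-O–CH3 bond is cut as well. This polarity pairs an electron-rich, hindered phenoxide with an activated aryl fluoride, the favourable direction for a crowded ether. The gain is that the hardest bond of the target comes from two simple partners. The demand is that the 8-phenoxide react and the chelated 5-oxygen does not, and that the hydroquinone be kept from air.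

5 from 3. The C8–O bond is cut. The 5-phenol directs an electrophilic oxygen to its para position, which is C8. The gain is that the 1,2,3,5-tetraoxygenated ring is reached from a ring with the natural 5,7-pattern. The demand is para-selective hydroxylation of a sparingly soluble phenoxide.

3 from 2 from 1. The 4'-O–CH2Ph and the 7-O–CH3 bonds are cut in turn. The three phenols of 1 differ in acidity (7 > 4' > chelated 5), so two successive Williamson steps can address them in that order. The gain is a bulk natural flavone as the source of all of flavone 2. The demand is mono-alkylation at O7 in the first step.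

## Other disconnections considered

Alternative 1: The cut is the C4–C4a bond of the pyranone of flavone 2. In the forward sense the (Z)-3-aryloxycinnamic acid A2, reached from 2-aryloxy-3,5-dimethoxyphenol A1 by a Ruhemann-type O-vinylation, would be cyclized with P2O5 in MeSO3H to the di-O-methyl mesylate A3 by intramolecular Friedel–Crafts acylation.
- In its favour: only one ortho position is open on the phenoxy ring of A2, and it is activated ortho and para by the two methoxy groups. The regiochemistry is therefore as unambiguous as in the chosen plan, an equal point.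
- In its favour: it needs no organolithium or low-temperature step, and the cycloacylation has no competing mode of closure, which makes it mechanistically the simpler key step and in that respect the better one.
- Against it: the hot acidic medium excludes a benzyl ether, so a mesylate has to be carried and removed separately, alongside two peri-demethylations.
- Against it: the acid must have, or reach by isomerization, the Z geometry.
- Against it, and decisive: A1 is the 1,2,3,5-tetraoxygenated benzene with the hindered ether already in place, and it would have to be built from the beginning. The chosen plan takes that ring ready-made from 1.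
- Comparison: both key steps close one ring with one C–C bond. Alternative 1 is likely the longer route once the supply of A1 and the three unmaskings are counted.

Alternative 2: The cut is the C5–C6 bond of ring A of flavone 2. In the forward sense NaH would generate the methyl ketone enolate of the pyranone keto ester A4. It attacks the ester on the neighbouring ring carbon in a Dieckmann-type Claisen closure, and enolization gives the 5,7-dihydroxy-8-aryloxyflavone A5.
- In its favour: this is the same reaction class as the chosen key step, but applied to the more crowded ring. The aryloxy group would be introduced on an sp3 carbon before ring A exists, so neither a nuclear oxidation nor a hindered ether synthesis is needed. In that structural respect it is the better idea.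
- In its favour: aromatization supplies the driving force, equal to the chosen step.
- Against it: A4 is a densely substituted 4-pyranone whose preparation is a multi-step problem of its own.
- Against it: its most acidic proton is the methine bearing the aryloxy group and not the methyl group, so the productive enolate must be reached by equilibration.
- Against it: a 4-pyranone with a neighbouring ester is a good Michael acceptor for the base.
- Against it: A5 still needs a selective 7-O-methylation, a peri-demethylation in flavone 1 and a debenzylation.
- Comparison: equal in the type of bond formed and ring closed, weaker in enolate regiocontrol, and clearly weaker in step economy.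

Alternative 3: The cut is the C2=C3 bond of the pyranone of flavone 2. In the forward sense the acylphosphorane A7, made from the 2-hydroxyacetophenone A6 by α-bromination, phosphonium salt formation and O-aroylation, would on heating close onto the carbonyl of its own 4-benzyloxybenzoate ester. This intramolecular Wittig reaction would give A8 and Ph3PO.
- In its favour: the conditions are neutral and the flavone oxidation level is reached without an oxidant.
- In its favour: regiochemistry is fixed by construction and the benzyl ether is tolerated.
- In its favour: A8 is a single Lewis-acid step from the target, since both peri-methyl ethers and the benzyl group should fall together. That endgame is one step shorter than the chosen one, and on mildness and endgame this alternative is the better.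
- Against it: A6 again contains the tetraoxygenated ring with the hindered ether, now with an acetyl group. A persulfate oxidation at the acetophenone stage would go para to the phenol, which is the wrong carbon, so the extra oxygen must be brought in another way.
- Against it: aroylation of a phenol flanked by acyl and aryloxy groups, and α-bromination beside electron-rich rings, are further weak points.
- Comparison: equal in bonds and rings formed by the key step, but behind the chosen plan on the accessibility of its precursor and therefore on overall length.

Key step: step 7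

Remark on the chemistry: in the intact pyrone the side-chain carbon cannot reach the lactone carbonyl, because the new bond would span the ring across O1. The ring transformation is therefore formulated through methanolysis of the lactone to the open ester 15 before the Claisen closure. Precursor 14 and product 16 are unaffected by this.

## Route

Step 1
Reactants: 1 apigenin (5,7,4'-trihydroxyflavone)
Product: 2 genkwanin (5,4'-dihydroxy-7-methoxyflavone)
Conditions: MeI (1.05 equiv), K2CO3 (1.0 equiv), DMF, 0 °C → rt
Reagents that add atoms: iodomethane, CI
Why: Williamson ether synthesis at the most acidic phenol; the 7-OH is a vinylogous acid through the C4 carbonyl, the 4'-OH is less acidic and the 5-OH is locked in a hydrogen bond, so one equivalent of base and MeI should methylate O7 first. Some 7,4'-dimethyl ether is to be expected and should be removable by chromatography.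

Step 2
Reactants: 2 genkwanin
Product: 3 4'-benzyloxy-5-hydroxy-7-methoxyflavone
Conditions: BnBr (1.2 equiv), K2CO3, DMF, 50 °C
Reagents that add atoms: benzyl bromide, BrCc1ccccc1
Why: Williamson benzylation of the only non-chelated phenol; the hydrogen-bonded 5-OH should not react at this temperature.

Step 3
Reactants: 3 4'-benzyloxy-5-hydroxy-7-methoxyflavone
Product: 5 4'-benzyloxy-5,8-dihydroxy-7-methoxyflavone, via potassium flavon-8-yl sulfate 4 (not isolated)
Conditions: K2S2O8, aq. KOH, pyridine, 10 °C → rt; then 2 M HCl, Na2SO3, 80 °C
Reagents that add atoms: potassium peroxydisulfate, [K+].[K+].[O-]S(=O)(=O)OOS(=O)(=O)[O-]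
Why: Elbs persulfate oxidation: the 5-phenoxide is attacked by peroxydisulfate at its para carbon C8 to give the aryl sulfate, which dilute acid hydrolyses to the phenol. This is the classical nuclear oxidation of 5-hydroxy-7-methoxyflavones, and sulfite keeps the hydroquinone from air oxidation.

Step 4
Reactants: 5 4'-benzyloxy-5,8-dihydroxy-7-methoxyflavone; 6 4-fluorobenzaldehyde
Product: 8 4-[(4'-benzyloxy-5,7-dimethoxyflavon-8-yl)oxy]benzaldehyde, via 5-hydroxy aldehyde 7 (not isolated)
Conditions: K2CO3, DMF (degassed), Ar, 100 °C; then MeI, K2CO3, 50 °C (sealed)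
Reagents that add atoms: iodomethane, CI
Why: Nucleophilic aromatic substitution through a Meisenheimer adduct: the free 8-phenoxide attacks the fluoride para to the formyl group, while the chelated 5-oxygen is a much poorer nucleophile. The 5-OH is then methylated in the same pot under more forcing Williamson conditions, which blocks later isomerization of flavone 2.

Step 5
Reactants: 8 4-[(4'-benzyloxy-5,7-dimethoxyflavon-8-yl)oxy]benzaldehyde; 9 malonic acid
Product: 10 (E)-3-{4-[(4'-benzyloxy-5,7-dimethoxyflavon-8-yl)oxy]phenyl}prop-2-enoic acid
Conditions: pyridine, piperidine (cat.), 90 °C; then aq. HCl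
Reagents that add atoms: none
Why: Knoevenagel condensation in the Doebner modification with decarboxylation in pyridine; the E acid is the thermodynamic product, and the non-enolizable aldehyde is far more electrophilic than the flavone.

Step 6
Reactants: 10 (E)-3-{4-[(4'-benzyloxy-5,7-dimethoxyflavon-8-yl)oxy]phenyl}prop-2-enoic acid; 11 4-methoxy-6-methyl-2H-pyran-2-one
Product: 14 6-{(E)-4-[4-(4'-benzyloxy-5,7-dimethoxyflavon-8-yloxy)phenyl]-2-oxobut-3-enyl}-4-methoxy-2H-pyran-2-one, via acyl imidazolide 12 (not isolated), via lithiated pyrone 13 (not isolated)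
Conditions: 10, CDI, THF, rt; 11 (3.3 equiv), LiN(iPr)2 (3.2 equiv), THF, −78 °C; add 12 to 13, −78 → −40 °C; aq. NH4Cl
Reagents that add atoms: none
Why: Crossed Claisen-type C-acylation: the amide base removes a proton from the 6-methyl group (vinylogous to the lactone carbonyl), and the resulting lithium dienolate should attack the hard, highly activated N-acylimidazole carbonyl in preference to the β-carbon. Three equivalents of the anion are budgeted, for the acyl transfer, for the acidic β-keto pyrone formed and for the imidazole set free by CDI. The anion is formed with the pyrone in slight excess so that no free amide base meets the flavone.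

Step 7
Reactants: 14 6-{(E)-4-[4-(4'-benzyloxy-5,7-dimethoxyflavon-8-yloxy)phenyl]-2-oxobut-3-enyl}-4-methoxy-2H-pyran-2-one
Product: 16 (E)-1-(2,6-dihydroxy-4-methoxyphenyl)-3-{4-[(4'-benzyloxy-5,7-dimethoxyflavon-8-yl)oxy]phenyl}prop-2-en-1-one, via ring-opened methyl ester 15 (not isolated)
Conditions: Mg(OMe)2 (excess), MeOH–THF, reflux; then 1 M HCl, 0 °C
Reagents that add atoms: none
Why: Methoxide held on magnesium should first open the lactone at the pyrone carbonyl, because the side-chain carbon cannot reach that carbon while the ring oxygen still ties C2 to C6; this gives the magnesium chelate of the enol-ether diketo ester 15, whose ester group and C4 methylene stay cis on the former C3=C4 bond. The methylene flanked by the two ketones, bound as a magnesium β-diketonate, then attacks the ester carbonyl in an intramolecular Claisen (Dieckmann-type) condensation, a 6-(enolexo)-exo-trig closure of the one new carbocycle that forms the C4a–C5 bond. Loss of methoxide and enolization of the cyclohexadienone give the benzene ring: the former lactone carbonyl oxygen and the former ring oxygen become the two phenols, and the pyrone methoxy group ends para to the acyl group. The closest known reaction type is the biomimetic Claisen cyclization of 3,5,7-triketo esters and of 6-(2-oxoalkyl)-4-methoxy-2-pyrones to acylphloroglucinols with Mg(OMe)2. No stereocenter is formed and the E geometry of the enone is not touched. The selectivity required is Claisen over aldol closure (attack of chain C2 on the cinnamoyl carbonyl); it should be secured by magnesium chelation, which places the nucleophile on the central methylene, by the enol ether at C3, which keeps C2 and C4 from forming a second diketone enolate, and by the absence of any further ketone in the chain. Flavone 2 should survive because its 5-methyl ether leaves a base-opened pyranone only one way to reclose, and conjugate addition of methoxide to the enone is reversible.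

Step 8
Reactants: 16 (E)-1-(2,6-dihydroxy-4-methoxyphenyl)-3-{4-[(4'-benzyloxy-5,7-dimethoxyflavon-8-yl)oxy]phenyl}prop-2-en-1-one
Product: 18 4'-[(4'-benzyloxy-5,7-dimethoxyflavon-8-yl)oxy]-5-hydroxy-7-methoxyflavone, via flavanone 17 (not isolated)
Conditions: I2 (0.1 equiv), DMSO, 120 °C
Reagents that add atoms: none
Why: Iodine–DMSO oxidative cyclization of a 2'-hydroxychalcone: 6-endo-trig oxa-Michael closure of either of the two equivalent phenols gives the racemic flavanone, and α-iodination and loss of HI give the flavone while DMSO re-oxidizes HI to I2. Any flavanone already formed during the acidic work-up of step 7 is the same intermediate, and its transient stereocenter at C2 is destroyed.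

Step 9
Reactants: 18 4'-[(4'-benzyloxy-5,7-dimethoxyflavon-8-yl)oxy]-5-hydroxy-7-methoxyflavone
Product: 19 5-hydroxy-4'-[(5,4'-dihydroxy-7-methoxyflavon-8-yl)oxy]-7-methoxyflavone (the target)
Conditions: BCl3 (excess), C6HMe5, CH2Cl2, −78 → 0 °C; then MeOH, aq. HCl
Reagents that add atoms: none
Why: Lewis-acid ether cleavage: the benzyl ether should go at low temperature with pentamethylbenzene trapping the benzyl cation, and on warming the 5-methyl ether of flavone 2 should be cleaved through a six-membered boron chelate with its C4 carbonyl. The two 7-methyl ethers lack such a chelate and the diaryl ether is inert, so both should remain.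

## Compound list

1 | apigenin (5,7,4'-trihydroxyflavone) | O=c1cc(-c2ccc(O)cc2)oc2cc(O)cc(O)c12 | starting material
2 | genkwanin (5,4'-dihydroxy-7-methoxyflavone) | COc1cc(O)c2c(=O)cc(-c3ccc(O)cc3)oc2c1 | intermediate
3 | 4'-benzyloxy-5-hydroxy-7-methoxyflavone | COc1cc(O)c2c(=O)cc(-c3ccc(OCc4ccccc4)cc3)oc2c1 | intermediate
4 | potassium 4'-benzyloxy-5-hydroxy-7-methoxyflavon-8-yl sulfate | COc1cc(O)c2c(=O)cc(-c3ccc(OCc4ccccc4)cc3)oc2c1OS(=O)(=O)[O-].[K+] | intermediate
5 | 4'-benzyloxy-5,8-dihydroxy-7-methoxyflavone | COc1cc(O)c2c(=O)cc(-c3ccc(OCc4ccccc4)cc3)oc2c1O | intermediate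
6 | 4-fluorobenzaldehyde | O=Cc1ccc(F)cc1 | starting material
7 | 4-[(4'-benzyloxy-5-hydroxy-7-methoxyflavon-8-yl)oxy]benzaldehyde | COc1cc(O)c2c(=O)cc(-c3ccc(OCc4ccccc4)cc3)oc2c1Oc1ccc(C=O)cc1 | intermediate
8 | 4-[(4'-benzyloxy-5,7-dimethoxyflavon-8-yl)oxy]benzaldehyde | COc1cc(OC)c2c(=O)cc(-c3ccc(OCc4ccccc4)cc3)oc2c1Oc1ccc(C=O)cc1 | intermediate
9 | malonic acid | OC(=O)CC(=O)O | starting material
10 | (E)-3-{4-[(4'-benzyloxy-5,7-dimethoxyflavon-8-yl)oxy]phenyl}prop-2-enoic acid | COc1cc(OC)c2c(=O)cc(-c3ccc(OCc4ccccc4)cc3)oc2c1Oc1ccc(/C=C/C(=O)O)cc1 | intermediate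
11 | 4-methoxy-6-methyl-2H-pyran-2-one | COc1cc(=O)oc(C)c1 | starting material
12 | (E)-1-(imidazol-1-yl)-3-{4-[(4'-benzyloxy-5,7-dimethoxyflavon-8-yl)oxy]phenyl}prop-2-en-1-one | COc1cc(OC)c2c(=O)cc(-c3ccc(OCc4ccccc4)cc3)oc2c1Oc1ccc(/C=C/C(=O)n2ccnc2)cc1 | intermediate
13 | (4-methoxy-2-oxo-2H-pyran-6-yl)methyllithium | COc1cc(=O)oc(C[Li])c1 | intermediate
14 | 6-{(E)-4-[4-(4'-benzyloxy-5,7-dimethoxyflavon-8-yloxy)phenyl]-2-oxobut-3-enyl}-4-methoxy-2H-pyran-2-one | COc1cc(=O)oc(CC(=O)/C=C/c2ccc(Oc3c(OC)cc(OC)c4c(=O)cc(-c5ccc(OCc6ccccc6)cc5)oc34)cc2)c1 | intermediate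
15 | methyl (2E,8E)-9-{4-[(4'-benzyloxy-5,7-dimethoxyflavon-8-yl)oxy]phenyl}-3-methoxy-5,7-dioxonona-2,8-dienoate (present as its magnesium enolate) | COC(=O)/C=C(/OC)CC(=O)CC(=O)/C=C/c1ccc(Oc2c(OC)cc(OC)c3c(=O)cc(-c4ccc(OCc5ccccc5)cc4)oc23)cc1 | intermediate
16 | (E)-1-(2,6-dihydroxy-4-methoxyphenyl)-3-{4-[(4'-benzyloxy-5,7-dimethoxyflavon-8-yl)oxy]phenyl}prop-2-en-1-one | COc1cc(O)c(C(=O)/C=C/c2ccc(Oc3c(OC)cc(OC)c4c(=O)cc(-c5ccc(OCc6ccccc6)cc5)oc34)cc2)c(O)c1 | intermediate
17 | racemic 4'-[(4'-benzyloxy-5,7-dimethoxyflavon-8-yl)oxy]-5-hydroxy-7-methoxyflavanone | COc1cc(O)c2c(c1)OC(CC2=O)c1ccc(Oc2c(OC)cc(OC)c3c(=O)cc(-c4ccc(OCc5ccccc5)cc4)oc23)cc1 | intermediate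
18 | 4'-[(4'-benzyloxy-5,7-dimethoxyflavon-8-yl)oxy]-5-hydroxy-7-methoxyflavone | COc1cc(O)c2c(=O)cc(-c3ccc(Oc4c(OC)cc(OC)c5c(=O)cc(-c6ccc(OCc7ccccc7)cc6)oc45)cc3)oc2c1 | intermediate
19 | 5-hydroxy-4'-[(5,4'-dihydroxy-7-methoxyflavon-8-yl)oxy]-7-methoxyflavone | COc1cc(O)c2c(=O)cc(-c3ccc(Oc4c(OC)cc(O)c5c(=O)cc(-c6ccc(O)cc6)oc45)cc3)oc2c1 | target

## Step count and least certain steps

Total step count: 9. Longest linear sequence: 9 steps, from 1 to 19; compounds 6, 9 and 11 enter as purchased partners.

Step 7 (key step). The closure may run in the aldol sense, with chain C2 attacking the cinnamoyl carbonyl. Methoxide or the enolate oxygen may add to the enone. The reaction may also stall at the opened ester. The cause is that the cinnamoyl chain offers a second electrophile that simple alkyl or aryl ketones lack. The fallback sets out from 8 and rejoins the route at 16, and buys ring A instead of making it. Purchased 2',6'-dihydroxy-4'-methoxyacetophenone F1 would be converted with MOMCl and iPr2NEt in CH2Cl2 into 1-[4-methoxy-2,6-bis(methoxymethoxy)phenyl]ethanone F2. Claisen–Schmidt condensation of F2 with 8 (KOH, EtOH–THF, rt) should give the bis(methoxymethyl) chalcone F3, and HCl in MeOH should remove both acetals to give 16.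

Step 6. The lithium dienolate may add in the 1,4 sense to the cinnamoyl unit, be quenched by proton transfer before acyl transfer is complete, or attack the pyranone of flavone 2. The cause is the soft, delocalized character of the anion and the several electrophilic sites of the acyl partner. The fallback sets out from 8 and rejoins at 14. Wittig homologation of 8 with Ph3P=CHCHO (toluene, 80 °C) should give the (E)-3-{4-[(4'-benzyloxy-5,7-dimethoxyflavon-8-yl)oxy]phenyl}prop-2-enal F4. Aldol addition of 13 to F4 (THF, −78 °C), a 1,2-addition that such pyrone anions undergo readily with aldehydes, should give the racemic allylic alcohol 6-{(E)-4-[4-(4'-benzyloxy-5,7-dimethoxyflavon-8-yloxy)phenyl]-2-hydroxybut-3-enyl}-4-methoxy-2H-pyran-2-one F5. Oxidation with Dess–Martin periodinane (CH2Cl2, rt) should give 14.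

Step 3. Conversion may be low and the hydroquinone may be oxidized further. The cause is the poor solubility of the benzylated phenoxide in aqueous alkali and the unproductive decomposition of persulfate. The fallback sets out from 3 and rejoins at 8 without any nuclear oxidation of a phenol.
- Methylation (MeI, K2CO3, DMF, 60 °C) should give 4'-benzyloxy-5,7-dimethoxyflavone F6.
- Iodination with I2 and CF3CO2Ag in CH2Cl2, which in 5,7-dimethoxyflavones goes to C8, should give 4'-benzyloxy-8-iodo-5,7-dimethoxyflavone F7.
- Miyaura borylation (B2pin2, PdCl2(dppf) as a divalent palladium precatalyst, KOAc, dioxane, 90 °C) should give the 8-pinacolboronate F8.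
- Oxidation (H2O2, aq. NaOH, THF, 0 °C) should give 4'-benzyloxy-8-hydroxy-5,7-dimethoxyflavone F9.
- Substitution of the fluoride of 6 by F9 (K2CO3, DMF, 100 °C) should give 8 directly.

Step 4. The hydroquinone may be oxidized to the quinone under base, and the 5-oxygen may be arylated as well. The cause is that both phenols are free while the molecule is heated with carbonate. The fallback sets out from 4 and rejoins at 8, so that the free hydroquinone never appears. The alkaline solution of sulfate 4 would be treated with Me2SO4 before any acid is added, to give potassium 4'-benzyloxy-5,7-dimethoxyflavon-8-yl sulfate F10. Acid hydrolysis of F10 should give 4'-benzyloxy-8-hydroxy-5,7-dimethoxyflavone F9, the phenol also reached in the fallback for step 3. Reaction of F9 with 6 (K2CO3, DMF, 100 °C) should give 8.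

Step 9. The peri-demethylation may be incomplete, or a 7-methyl ether may be lost, most plausibly the one in flavone 2, which sits next to the 8-aryloxy oxygen and can form a five-membered boron chelate. The fallback sets out from 18 and rejoins at 19, and separates the two unmaskings. Hydrogenolysis (H2, Pd/C as zerovalent palladium on carbon, THF–EtOAc, rt) should give 5-hydroxy-4'-[(4'-hydroxy-5,7-dimethoxyflavon-8-yl)oxy]-7-methoxyflavone F11. AlCl3 in MeCN (rt to 50 °C), a milder reagent that is selective for the chelated peri-methyl ether, should then give 19.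

## Further compounds

F1 | step 7 | 2',6'-dihydroxy-4'-methoxyacetophenone (purchased) | COc1cc(O)c(C(C)=O)c(O)c1
F2 | step 7 | 1-[4-methoxy-2,6-bis(methoxymethoxy)phenyl]ethanone | COCOc1cc(OC)cc(OCOC)c1C(C)=O
F3 | step 7 | (E)-1-[4-methoxy-2,6-bis(methoxymethoxy)phenyl]-3-{4-[(4'-benzyloxy-5,7-dimethoxyflavon-8-yl)oxy]phenyl}prop-2-en-1-one | COCOc1cc(OC)cc(OCOC)c1C(=O)/C=C/c1ccc(Oc2c(OC)cc(OC)c3c(=O)cc(-c4ccc(OCc5ccccc5)cc4)oc23)cc1
F4 | step 6 | (E)-3-{4-[(4'-benzyloxy-5,7-dimethoxyflavon-8-yl)oxy]phenyl}prop-2-enal | COc1cc(OC)c2c(=O)cc(-c3ccc(OCc4ccccc4)cc3)oc2c1Oc1ccc(/C=C/C=O)cc1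
F5 | step 6 | racemic 6-{(E)-4-[4-(4'-benzyloxy-5,7-dimethoxyflavon-8-yloxy)phenyl]-2-hydroxybut-3-enyl}-4-methoxy-2H-pyran-2-one | COc1cc(=O)oc(CC(O)/C=C/c2ccc(Oc3c(OC)cc(OC)c4c(=O)cc(-c5ccc(OCc6ccccc6)cc5)oc34)cc2)c1
F6 | step 3 | 4'-benzyloxy-5,7-dimethoxyflavone | COc1cc(OC)c2c(=O)cc(-c3ccc(OCc4ccccc4)cc3)oc2c1
F7 | step 3 | 4'-benzyloxy-8-iodo-5,7-dimethoxyflavone | COc1cc(OC)c2c(=O)cc(-c3ccc(OCc4ccccc4)cc3)oc2c1I
F8 | step 3 | 4'-benzyloxy-5,7-dimethoxy-8-(4,4,5,5-tetramethyl-1,3,2-dioxaborolan-2-yl)flavone | COc1cc(OC)c2c(=O)cc(-c3ccc(OCc4ccccc4)cc3)oc2c1B1OC(C)(C)C(C)(C)O1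
F9 | step 3 | 4'-benzyloxy-8-hydroxy-5,7-dimethoxyflavone | COc1cc(OC)c2c(=O)cc(-c3ccc(OCc4ccccc4)cc3)oc2c1O
F10 | step 4 | potassium 4'-benzyloxy-5,7-dimethoxyflavon-8-yl sulfate | COc1cc(OC)c2c(=O)cc(-c3ccc(OCc4ccccc4)cc3)oc2c1OS(=O)(=O)[O-].[K+]
F11 | step 9 | 5-hydroxy-4'-[(4'-hydroxy-5,7-dimethoxyflavon-8-yl)oxy]-7-methoxyflavone | COc1cc(O)c2c(=O)cc(-c3ccc(Oc4c(OC)cc(OC)c5c(=O)cc(-c6ccc(O)cc6)oc45)cc3)oc2c1
A1 | alternative 1 | 2-[4-(5,7-dimethoxy-4-oxo-4H-chromen-2-yl)phenoxy]-3,5-dimethoxyphenol | COc1cc(O)c(Oc2ccc(cc2)-c2cc(=O)c3c(OC)cc(OC)cc3o2)c(OC)c1
A2 | alternative 1 | (Z)-3-{2-[4-(5,7-dimethoxy-4-oxo-4H-chromen-2-yl)phenoxy]-3,5-dimethoxyphenoxy}-3-[4-(methylsulfonyloxy)phenyl]prop-2-enoic acid | OC(=O)/C=C(\Oc1cc(OC)cc(OC)c1Oc1ccc(cc1)-c1cc(=O)c2c(OC)cc(OC)cc2o1)c1ccc(OS(C)(=O)=O)cc1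
A3 | alternative 1 | 5,7-dimethoxy-4'-{[5,7-dimethoxy-4'-(methylsulfonyloxy)flavon-8-yl]oxy}flavone | COc1cc(OC)c2c(=O)cc(-c3ccc(Oc4c(OC)cc(OC)c5c(=O)cc(-c6ccc(OS(C)(=O)=O)cc6)oc45)cc3)oc2c1
A4 | alternative 2 | racemic methyl 6-(4-benzyloxyphenyl)-2-{1-[4-(5,7-dimethoxy-4-oxo-4H-chromen-2-yl)phenoxy]-2-oxopropyl}-4-oxo-4H-pyran-3-carboxylate | COC(=O)c1c(C(Oc2ccc(cc2)-c2cc(=O)c3c(OC)cc(OC)cc3o2)C(C)=O)oc(cc1=O)-c1ccc(OCc2ccccc2)cc1
A5 | alternative 2 | 4'-[(4'-benzyloxy-5,7-dihydroxyflavon-8-yl)oxy]-5,7-dimethoxyflavone | COc1cc(OC)c2c(=O)cc(-c3ccc(Oc4c(O)cc(O)c5c(=O)cc(-c6ccc(OCc7ccccc7)cc6)oc45)cc3)oc2c1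
A6 | alternative 3 | 1-{3-[4-(5,7-dimethoxy-4-oxo-4H-chromen-2-yl)phenoxy]-2-hydroxy-4,6-dimethoxyphenyl}ethanone | CC(=O)c1c(OC)cc(OC)c(Oc2ccc(cc2)-c2cc(=O)c3c(OC)cc(OC)cc3o2)c1O
A7 | alternative 3 | 2-{3-[4-(5,7-dimethoxy-4-oxo-4H-chromen-2-yl)phenoxy]-4,6-dimethoxy-2-[(4-benzyloxybenzoyl)oxy]phenyl}-2-oxoethylidene(triphenyl)phosphorane | COc1cc(OC)c(C(=O)C=P(c2ccccc2)(c2ccccc2)c2ccccc2)c(OC(=O)c2ccc(OCc3ccccc3)cc2)c1Oc1ccc(cc1)-c1cc(=O)c2c(OC)cc(OC)cc2o1
A8 | alternative 3 | 4'-[(4'-benzyloxy-5,7-dimethoxyflavon-8-yl)oxy]-5,7-dimethoxyflavone | COc1cc(OC)c2c(=O)cc(-c3ccc(Oc4c(OC)cc(OC)c5c(=O)cc(-c6ccc(OCc7ccccc7)cc6)oc45)cc3)oc2c1
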